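**Plan**

- Retrosynthesis: the three methoxymethyl (MOM) acetals and the C4 ketone level are removed first. Ring C is then cut at C3–C4 and at O1–C8a in one step. This gives a ring A aldehyde 8 (C4 as CHO, fluorine on the future C8a, the 1,1-dimethylallyl group already at C6) and the ring B chlorohydrin 13, which carries C3, C2 and O1.
- Enabling feature: on ring A the carbonyl carbon C4 and the C–F carbon C8a are two electrophilic sites in a 1,3-relationship, and O5 and O7 are both meta to C8a. They are matched by the 1,3-dinucleophile C3 (carbanion) / O1 (oxide) held on the stereogenic C2.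
- Forward, ring A: 5-fluororesorcinol is formylated, mono-protected, O-prenylated, rearranged (aromatic Claisen) to put the 1,1-dimethylallyl group between the two oxygens, and protected again. Ring B piece: acetovanillone is protected, α-chlorinated and reduced enantioselectively.
- Key step: the C,O-dianion of 13 adds to aldehyde 8 and the resulting oxide displaces fluoride, closing ring C as flavan-4-ol 16. Oxidation gives flavanone 17 and acid removes the acetals to give 18.
- Stereochemistry: the only stereocentre (C2) is set by asymmetric transfer hydrogenation in step 8. No bond to it is made or broken afterwards, and the ketone is unveiled only after the last basic step.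

Key step: step 9

Assumption: 5-fluororesorcinol and acetovanillone are taken as the commercial starting materials; 16 is carried as the mixture of C4 epimers, which converge in step 10.

**Route**

Step 1
Reactants: 1 5-fluorobenzene-1,3-diol
Product: 3 2-fluoro-4,6-dihydroxybenzaldehyde, via aryl iminium chloride 2 (not isolated)
Conditions: POCl3, DMF, MeCN, 0 °C to rt; then H2O, 50 °C
Reagents that add atoms: N,N-dimethylformamide CN(C)C=O; water O
Why: Vilsmeier–Haack formylation should attack the ring carbon para to one hydroxyl and ortho to the other (next to fluorine) in preference to the more hindered carbon between the two hydroxyls, and hydrolysis of the iminium salt gives the aldehyde.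

Step 2
Reactants: 3 2-fluoro-4,6-dihydroxybenzaldehyde
Product: 4 2-fluoro-6-hydroxy-4-(methoxymethoxy)benzaldehyde
Conditions: MOMCl (1.05 equiv), i-Pr2NEt, CH2Cl2, 0 °C
Reagents that add atoms: chloromethyl methyl ether COCCl
Why: Williamson-type O-alkylation should select the para hydroxyl, which is more acidic and not tied up in the hydrogen bond to the aldehyde.

Step 3
Reactants: 4 2-fluoro-6-hydroxy-4-(methoxymethoxy)benzaldehyde
Product: 5 2-fluoro-4-(methoxymethoxy)-6-[(3-methylbut-2-en-1-yl)oxy]benzaldehyde
Conditions: prenyl bromide, K2CO3, DMF, rt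
Reagents that add atoms: 1-bromo-3-methylbut-2-ene CC(C)=CCBr
Why: Williamson ether synthesis on the remaining phenol with a reactive primary allylic bromide should give the aryl prenyl ether needed for the rearrangement.

Step 4
Reactants: 5 2-fluoro-4-(methoxymethoxy)-6-[(3-methylbut-2-en-1-yl)oxy]benzaldehyde
Product: 7 6-fluoro-2-hydroxy-4-(methoxymethoxy)-3-(2-methylbut-3-en-2-yl)benzaldehyde, via ortho-dienone 6 (not isolated)
Conditions: Eu(fod)3 (10 mol %; fod = 6,6,7,7,8,8,8-heptafluoro-2,2-dimethyl-3,5-octanedionate), CHCl3, 40 °C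
Reagents that add atoms: none
Why: Aromatic Claisen rearrangement, accelerated by chelation of the europium complex between the aldehyde and ether oxygens, can only reach the free ortho carbon between the two oxygens (the other ortho carbon carries CHO), so the [3,3] shift with allyl inversion should place the 1,1-dimethylallyl group there, and the low temperature is meant to let enolisation of 6 outrun a second (Cope) shift.

Step 5
Reactants: 7 6-fluoro-2-hydroxy-4-(methoxymethoxy)-3-(2-methylbut-3-en-2-yl)benzaldehyde
Product: 8 6-fluoro-2,4-bis(methoxymethoxy)-3-(2-methylbut-3-en-2-yl)benzaldehyde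
Conditions: MOMCl, Cs2CO3, DMF, rt
Reagents that add atoms: chloromethyl methyl ether COCCl
Why: Williamson-type O-alkylation with a caesium phenoxide in DMF and a small, very reactive electrophile should overcome the hydrogen bonding and the flanking tertiary group.

Step 6
Reactants: 9 1-(4-hydroxy-3-methoxyphenyl)ethan-1-one
Product: 10 1-[3-methoxy-4-(methoxymethoxy)phenyl]ethan-1-one
Conditions: MOMCl, i-Pr2NEt, CH2Cl2, 0 °C to rt
Reagents that add atoms: chloromethyl methyl ether COCCl
Why: Williamson-type O-alkylation of a free para-acyl phenol is routine and gives a base-stable acetal that survives the organolithium chemistry ahead.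

Step 7
Reactants: 10 1-[3-methoxy-4-(methoxymethoxy)phenyl]ethan-1-one
Product: 12 2-chloro-1-[3-methoxy-4-(methoxymethoxy)phenyl]ethan-1-one, via trimethylsilyl enol ether 11 (not isolated)
Conditions: LiHMDS, TMSCl, THF, −78 °C; then NCS, 0 °C
Reagents that add atoms: N-chlorosuccinimide O=C1CCC(=O)N1Cl
Why: Electrophilic α-chlorination of a silyl enol ether is acid-free and should be mono-selective, so the MOM ether and the electron-rich ring are left alone.

Step 8
Reactants: 12 2-chloro-1-[3-methoxy-4-(methoxymethoxy)phenyl]ethan-1-one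
Product: 13 (1R)-2-chloro-1-[3-methoxy-4-(methoxymethoxy)phenyl]ethan-1-ol
Conditions: RuCl[(S,S)-TsDPEN](p-cymene) (1 mol %), HCO2H/Et3N (5:2), EtOAc, rt
Reagents that add atoms: none
Why: Asymmetric transfer hydrogenation with the (S,S) catalyst should deliver hydride to the face that gives (S)-1-arylethanols from aryl methyl ketones, which here carries the descriptor R because CH2Cl outranks aryl, and this sets the centre that becomes C2 (S) of the target.

Step 9
Reactants: 13 (1R)-2-chloro-1-[3-methoxy-4-(methoxymethoxy)phenyl]ethan-1-ol; 8 6-fluoro-2,4-bis(methoxymethoxy)-3-(2-methylbut-3-en-2-yl)benzaldehyde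
Product: 16 (2S)-2-[3-methoxy-4-(methoxymethoxy)phenyl]-5,7-bis(methoxymethoxy)-6-(2-methylbut-3-en-2-yl)-3,4-dihydro-2H-chromen-4-ol (both C4 epimers), via C-lithiated lithium alkoxide 14 (not isolated), via dilithium 1,3-diolate 15 (not isolated)
Conditions: 13 (1.2 equiv), n-BuLi, THF, −78 °C; LiC10H8 (lithium naphthalenide, 2.0 equiv per 13), −78 °C; 8, −78 °C; then KOt-Bu (1.2 equiv), DMF, 60 °C; H2O
Reagents that add atoms: none
Why: Deprotonation and reductive lithiation of the C–Cl bond of 13 should give the β-oxido organolithium 14, in which the oxide is too poor a leaving group for β-elimination at −78 °C; its carbanion adds to the aldehyde of 8 (bond C3–C4) and, after potassium exchange and warming, the C2 oxide of 15 attacks the fluorine-bearing ring carbon ortho to the new carbinol and expels fluoride through a Meisenheimer-type anion (bond O1–C8a). The closest known reaction types are the addition of β-oxido organolithiums to carbonyl compounds (1,3-diol synthesis) and the intramolecular SNAr etherification of fluoroarenes by tethered alkoxides that gives chromans and flavans. Ring C closes as a six-membered ring by ipso addition–elimination at an sp2 carbon (formally 6-exo-trig). The C2 stereocentre is that of 13 and no bond to it is made or broken (the descriptor changes from R to S only because the ligand priorities change), while the C4 carbinol forms as an epimer mixture that step 10 erases. The step needs chemoselectivity for the C2 oxide and a defined site of O-arylation: the C4 oxide could only close a four-membered ring, the single fluorine fixes which ortho carbon becomes C8a (so the 6- and not the 8-substituted chromane results), and the O5 and O7 acetal oxygens are both meta to that carbon and so stabilise the anionic intermediate inductively without donating into it. Holding C4 at the alcohol level keeps the base-mediated closure free of the retro-aldol and β-elimination channels of a β-oxido ketone that would erode C2, and the 1,1-dimethylallyl group has no allylic hydrogen to isomerise.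

Step 10
Reactants: 16 (2S)-2-[3-methoxy-4-(methoxymethoxy)phenyl]-5,7-bis(methoxymethoxy)-6-(2-methylbut-3-en-2-yl)-3,4-dihydro-2H-chromen-4-ol (both C4 epimers)
Product: 17 (2S)-2-[3-methoxy-4-(methoxymethoxy)phenyl]-5,7-bis(methoxymethoxy)-6-(2-methylbut-3-en-2-yl)-2,3-dihydro-4H-chromen-4-one
Conditions: Dess–Martin periodinane, pyridine, CH2Cl2, 0 °C to rt
Reagents that add atoms: none
Why: Dess–Martin oxidation of the benzylic secondary alcohol under buffered, non-basic conditions should converge both epimers to the flavanone without touching the terminal alkene or the C2 centre.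

Step 11
Reactants: 17 (2S)-2-[3-methoxy-4-(methoxymethoxy)phenyl]-5,7-bis(methoxymethoxy)-6-(2-methylbut-3-en-2-yl)-2,3-dihydro-4H-chromen-4-one
Product: 18 (2S)-5,7-dihydroxy-2-(4-hydroxy-3-methoxyphenyl)-6-(2-methylbut-3-en-2-yl)-2,3-dihydro-4H-chromen-4-one
Conditions: HCl (3 M aq), MeOH, 40 °C
Reagents that add atoms: none
Why: Acid-catalysed acetal exchange with methanol removes all three MOM groups (the one next to the carbonyl fastest), conditions under which a flavanone C2 centre is configurationally stable and the aryl methyl ether is untouched.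

**Compound list**

1 | 5-fluorobenzene-1,3-diol (5-fluororesorcinol) | Oc1cc(O)cc(F)c1 | starting material
2 | [(2-fluoro-4,6-dihydroxyphenyl)methylidene]dimethylammonium chloride | C[N+](C)=Cc1c(O)cc(O)cc1F.[Cl-] | intermediate
3 | 2-fluoro-4,6-dihydroxybenzaldehyde | O=Cc1c(O)cc(O)cc1F | intermediate
4 | 2-fluoro-6-hydroxy-4-(methoxymethoxy)benzaldehyde | O=Cc1c(O)cc(OCOC)cc1F | intermediate
5 | 2-fluoro-4-(methoxymethoxy)-6-[(3-methylbut-2-en-1-yl)oxy]benzaldehyde | O=Cc1c(OCC=C(C)C)cc(OCOC)cc1F | intermediate
6 | 2-fluoro-4-(methoxymethoxy)-5-(2-methylbut-3-en-2-yl)-6-oxocyclohexa-1,3-diene-1-carbaldehyde (racemic) | O=CC1=C(F)C=C(OCOC)C(C(C)(C)C=C)C1=O | intermediate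
7 | 6-fluoro-2-hydroxy-4-(methoxymethoxy)-3-(2-methylbut-3-en-2-yl)benzaldehyde | O=Cc1c(O)c(C(C)(C)C=C)c(OCOC)cc1F | intermediate
8 | 6-fluoro-2,4-bis(methoxymethoxy)-3-(2-methylbut-3-en-2-yl)benzaldehyde | O=Cc1c(OCOC)c(C(C)(C)C=C)c(OCOC)cc1F | intermediate
9 | 1-(4-hydroxy-3-methoxyphenyl)ethan-1-one (acetovanillone) | CC(=O)c1ccc(O)c(OC)c1 | starting material
10 | 1-[3-methoxy-4-(methoxymethoxy)phenyl]ethan-1-one | CC(=O)c1ccc(OCOC)c(OC)c1 | intermediate
11 | {1-[3-methoxy-4-(methoxymethoxy)phenyl]ethenyl}oxy(trimethyl)silane | C=C(O[Si](C)(C)C)c1ccc(OCOC)c(OC)c1 | intermediate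
12 | 2-chloro-1-[3-methoxy-4-(methoxymethoxy)phenyl]ethan-1-one | O=C(CCl)c1ccc(OCOC)c(OC)c1 | intermediate
13 | (1R)-2-chloro-1-[3-methoxy-4-(methoxymethoxy)phenyl]ethan-1-ol | O[C@@H](CCl)c1ccc(OCOC)c(OC)c1 | intermediate
14 | lithium 2-lithio-1-[3-methoxy-4-(methoxymethoxy)phenyl]ethan-1-olate (spatial arrangement of 13 retained) | [Li]O[C@@H](C[Li])c1ccc(OCOC)c(OC)c1 | intermediate
15 | dilithium 1-[6-fluoro-2,4-bis(methoxymethoxy)-3-(2-methylbut-3-en-2-yl)phenyl]-3-[3-methoxy-4-(methoxymethoxy)phenyl]propane-1,3-diolate (3S; both C1 epimers) | [Li]O[C@@H](CC(O[Li])c1c(F)cc(OCOC)c(C(C)(C)C=C)c1OCOC)c2ccc(OCOC)c(OC)c2 | intermediate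
16 | (2S)-2-[3-methoxy-4-(methoxymethoxy)phenyl]-5,7-bis(methoxymethoxy)-6-(2-methylbut-3-en-2-yl)-3,4-dihydro-2H-chromen-4-ol (both C4 epimers) | C=CC(C)(C)c1c(OCOC)cc2c(c1OCOC)C(O)C[C@@H](c3ccc(OCOC)c(OC)c3)O2 | intermediate
17 | (2S)-2-[3-methoxy-4-(methoxymethoxy)phenyl]-5,7-bis(methoxymethoxy)-6-(2-methylbut-3-en-2-yl)-2,3-dihydro-4H-chromen-4-one | C=CC(C)(C)c1c(OCOC)cc2c(c1OCOC)C(=O)C[C@@H](c3ccc(OCOC)c(OC)c3)O2 | intermediate
18 | (2S)-5,7-dihydroxy-2-(4-hydroxy-3-methoxyphenyl)-6-(2-methylbut-3-en-2-yl)-2,3-dihydro-4H-chromen-4-one | C=CC(C)(C)c1c(O)cc2c(c1O)C(=O)C[C@@H](c3ccc(O)c(OC)c3)O2 | target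

**Step count**

Total: 11 steps. Longest linear sequence: 8 steps (steps 1–5, then 9–11); the ring B branch is steps 6–8.

**Steps most likely to fail**

Step 9. The dianion 14 may lose lithium oxide by β-elimination (giving the styrene) before it meets the aldehyde, or fluoride displacement may be too slow on a ring that has no conjugating acceptor. The fallback reverses the polarity of the C3–C4 bond formation and makes the two bonds stepwise; it sets out from 8 and 13 and comes back at 17, so step 10 is not needed. Aldehyde 8 is converted with propane-1,3-dithiol and catalytic I2 in CH2Cl2 into the 2-aryl-1,3-dithiane F1. Chlorohydrin 13 is closed with K2CO3 in MeOH to the (R)-aryl oxirane F2. F1 is lithiated (n-BuLi, THF, −30 °C) and should open F2 at its CH2 carbon, leaving the stereocentre untouched, to give the hydroxy dithiane F3. KOt-Bu in DMF then closes ring C by fluoride displacement, helped by the geminal disubstitution at C4, to the spiro-dithiane F4. MeI and NaHCO3 in aqueous MeCN unmask the ketone and give 17.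

Step 4. In dienone 6 a second [3,3] (Cope) shift may carry the allyl group on to the free para carbon (between fluorine and the MOM ether) before enolisation, giving the normal prenyl isomer instead of the 1,1-dimethylallyl phenol. The fallback blocks that carbon; it sets out from 4 and comes back at 8, replacing steps 3–5. Phenol 4 is brominated para to the hydroxyl with NBS in MeCN at 0 °C to the bromo phenol F5. Prenyl bromide and K2CO3 in DMF give the bromo prenyl ether F6. The Claisen rearrangement (Eu(fod)3 or heat) can now only stop at the ortho position and gives the bromo 1,1-dimethylallyl phenol F7. MOMCl and Cs2CO3 give the bromo bis-acetal F8. Reductive removal of bromine with Pd(OAc)2, PPh3, HCO2H and Et3N in DMF at 60 °C gives 8.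

Step 11. Protonation of the very electron-rich ring carbon C6 may lead to loss or 1,3-shift of the tertiary allyl group, or a flanking phenol may add to the vinyl group under Brønsted acid. The fallback avoids protic acid by exchanging the acetals for silyl ethers; it sets out from 17 and comes back at 18. Treatment of 17 with TESOTf and 2,2'-bipyridyl in CH2Cl2 at 0 °C should convert the three aryl MOM ethers directly into the tris(triethylsilyl) ether F9. HF·pyridine in THF/pyridine at 0 °C then frees the three phenols to give 18.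

Further compounds
F1 | step 9 | 2-[6-fluoro-2,4-bis(methoxymethoxy)-3-(2-methylbut-3-en-2-yl)phenyl]-1,3-dithiane | C=CC(C)(C)c1c(OCOC)cc(F)c(C2SCCCS2)c1OCOC
F2 | step 9 | (2R)-2-[3-methoxy-4-(methoxymethoxy)phenyl]oxirane | C1O[C@@H]1c2ccc(OCOC)c(OC)c2
F3 | step 9 | (1S)-2-{2-[6-fluoro-2,4-bis(methoxymethoxy)-3-(2-methylbut-3-en-2-yl)phenyl]-1,3-dithian-2-yl}-1-[3-methoxy-4-(methoxymethoxy)phenyl]ethan-1-ol | O[C@@H](CC1(SCCCS1)c2c(F)cc(OCOC)c(C(C)(C)C=C)c2OCOC)c3ccc(OCOC)c(OC)c3
F4 | step 9 | (2S)-2-[3-methoxy-4-(methoxymethoxy)phenyl]-5,7-bis(methoxymethoxy)-6-(2-methylbut-3-en-2-yl)-2,3-dihydrospiro[chromene-4,2'-[1,3]dithiane] | C=CC(C)(C)c1c(OCOC)cc2c(c1OCOC)C3(SCCCS3)C[C@@H](c4ccc(OCOC)c(OC)c4)O2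
F5 | step 4 | 3-bromo-2-fluoro-6-hydroxy-4-(methoxymethoxy)benzaldehyde | O=Cc1c(O)cc(OCOC)c(Br)c1F
F6 | step 4 | 3-bromo-2-fluoro-4-(methoxymethoxy)-6-[(3-methylbut-2-en-1-yl)oxy]benzaldehyde | O=Cc1c(OCC=C(C)C)cc(OCOC)c(Br)c1F
F7 | step 4 | 3-bromo-2-fluoro-6-hydroxy-4-(methoxymethoxy)-5-(2-methylbut-3-en-2-yl)benzaldehyde | O=Cc1c(O)c(C(C)(C)C=C)c(OCOC)c(Br)c1F
F8 | step 4 | 3-bromo-2-fluoro-4,6-bis(methoxymethoxy)-5-(2-methylbut-3-en-2-yl)benzaldehyde | O=Cc1c(OCOC)c(C(C)(C)C=C)c(OCOC)c(Br)c1F
F9 | step 11 | (2S)-2-[3-methoxy-4-(triethylsilyloxy)phenyl]-6-(2-methylbut-3-en-2-yl)-5,7-bis(triethylsilyloxy)-2,3-dihydro-4H-chromen-4-one | C=CC(C)(C)c1c(O[Si](CC)(CC)CC)cc2c(c1O[Si](CC)(CC)CC)C(=O)C[C@@H](c3ccc(O[Si](CC)(CC)CC)c(OC)c3)O2
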